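The constants stand for no real mixture; the rest is arithmetic.

**Your hunch.** The ratio of the forward opening of starting material to its quench by protic impurity in gamma at the start is 0.34. The quench is therefore faster in gamma at the start. In theta the quench constant times the starting material times the time is 6.80, so I book the 0.330 M of protic impurity off the charge in gamma, zeta, theta and delta, which leaves a pool of 0.770 M. You expect delta to give the most target, and the balance favours you: its equilibrium constant is 2.10 M against 0.894 M in gamma. I still bet against delta.

common to all: starting material 1.1 M; protic impurity 0.330 M; time 12 h

| flask | temperature |
|---|---|
| gamma | 10 °C |
| zeta | 25 °C |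
| theta | −5 °C |
| delta | 40 °C |

- the flask with the highest amount of target, in percent of the starting material charged ("all alike" if they lie within 1.5 percentage points) (gamma / zeta / theta / delta / all alike)
- final target, as a percentage of the starting material charged, in gamma
- final target, as a percentage of the starting material charged, in zeta
- final target, as a percentage of the starting material charged, in theta
- final target, as a percentage of the starting material charged, in delta

    starting material ⇌ target + by-product (K1 = 1.4 M, k1 = 1.2 h⁻¹, Ea1 = 87.0 kJ mol⁻¹, ΔH1 = 21.0 kJ mol⁻¹)
    starting material + protic impurity → quenched substrate (k2 = 4.7 M⁻¹ h⁻¹, Ea2 = 49.0 kJ mol⁻¹)
    starting material + target → side product A (k3 = 0.091 M⁻¹ h⁻¹, Ea3 = 82.0 kJ mol⁻¹)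
    target + by-product → side product B (k4 = 0.026 M⁻¹ h⁻¹, Ea4 = 78.0 kJ mol⁻¹)
    (constants at 25 °C)

- percent here means starting material units held: one side product A counts as two
- at 25 °C the constants are as listed, elsewhere as the activation energies and enthalpies make them

**Drain count.** At balance the pool splits so that target times by-product over starting material equals the constant, which puts 0.495 M of target in gamma. For the loss I multiply the time by the pseudo-first-order loss constant of target at balance amounts: the constant for side product A times the starting material, plus the constant for side product B times the by-product. In gamma this gives 0.0812, and I call it the drain count. Both losses are second order in the pool, so I divide the balance amount by one plus the count.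

**Four flasks.** Zeta holds 0.552 M at balance with a count of 0.410. Delta holds 0.599 M with a count of 1.75, so its drain outruns its better balance. Theta is a different case: the forward constant times the time is 0.284 against 2.24 in gamma, so I reckon theta by the opening of the pool and not by balance. I commit to 41.7 % in gamma, 35.6 % in zeta, 17.3 % in theta and 19.8 % in delta, and the winner is gamma.

**The result.** The forecast, with numbers of its own and not mine, names gamma with 42 % in gamma, 36.5 % in zeta, 18.5 % in theta and 20 % in delta, on the ground that “10 °C is the best compromise”. The simulation gives gamma as the winner, with 41.5 % in gamma, 35.3 % in zeta, 17.7 % in theta and 18.3 % in delta.

**Heavier charge.** Gamma's count of 0.0812 belongs to a charge of 1.1 M. The neighbour flask is gamma with 2.8 M of starting material, so its pool is 2.47 M and its balance holds 1.10 M of target. Its drain count rises to 0.324, and the same division gives 29.7 % of the charge. The simulated neighbour flask ends with 31.7 % of target, against 41.5 % in gamma, and starting material is its largest share at 39.9 %.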